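**Retrosynthetic overview**

1. Rings: A = trioxygenated ring bearing the carbinol, B = para-phenylene, C = ring with CH2CH2, O-aryl and OH, D = meta-phenylene. The target comes from macrocycle 23 (fluoride, then H2), and 23 from macrocyclic 6-alkyl-3-aryloxycyclohex-2-enone 20 by C=O reduction, dehydration and dehydrogenation.
2. Enone 20 comes from closure of the 18-membered ring by intramolecular kinetic α′-alkylation (Stork–Danheiser type) of vinylogous ester 18; the bond formed joins C6 of the cyclohexenone (future ring B) to the terminal CH2 of the CH2CH2I arm on ring C.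
3. Enabling feature: ring B carries only two substituents, para to each other, the ether O (to C3 of ring A) and the bridge CH2. This O/C para pair is the C3–O / C6 (α′) pair of a 3-aryloxycyclohex-2-en-1-one, so ring B is carried as a cyclohexane-1,3-dione-level ring. Its extra C1 carbonyl lets the ring A phenol be attached by addition–elimination, makes C6 the enolate carbon, and is erased on aromatization.
4. Iodide 18 comes from 3-chlorocyclohex-2-enone and phenol carbinol 14; 14 from asymmetric transfer hydrogenation of ketone 13; 13 from Weinreb amide 11 (methyl gallate, O4/O5 as Ph2C ketal) and the benzylic Grignard reagent of dichloride 8 (ring C–O–ring D by SNAr, CHO → vinyl → CH2CH2Cl).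
5. Order of ring events: C–O–D diaryl ether; ring A joined by a C–C bond and the stereocentre set; cyclohexenone (ring B precursor) hung on the ring A oxygen; macrocycle closed at C6(B)–CH2; ring B aromatized; deprotection.

Key step: step 13

Remark: the carbinol carbon of the target is (S) (OH > ring A carbon > CH2Ar > H).
Remark: ring B locants refer to the cyclohexenone (C1 = C=O, C3 = C–O–ring A, C6 = α′ carbon); the sp3 centres created at C6 and C1 are erased on aromatization.
Remark: compounds 1, 3, 9 and 15 are taken as commercial.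

**Route**

Step 1
Reactants: 1 2-fluoro-3-hydroxybenzaldehyde
Product: 2 3-(benzyloxy)-2-fluorobenzaldehyde
Conditions: BnBr, K2CO3, DMF, rt
Reagents that add atoms: benzyl bromide, BrCc1ccccc1
Why: Williamson O-benzylation of the phenoxide; the benzyl ether should survive until the final hydrogenolysis.

Step 2
Reactants: 2 3-(benzyloxy)-2-fluorobenzaldehyde; 3 3-hydroxybenzyl alcohol
Product: 4 3-(benzyloxy)-2-[3-(hydroxymethyl)phenoxy]benzaldehyde
Conditions: K2CO3, DMF, 110 °C
Reagents that add atoms: none
Why: SNAr (Meisenheimer pathway) of the phenoxide on the fluoride activated by the ortho formyl group; carbonate should not deprotonate the aliphatic OH, so only the phenol is arylated.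

Step 3
Reactants: 4 3-(benzyloxy)-2-[3-(hydroxymethyl)phenoxy]benzaldehyde
Product: 5 {3-[2-(benzyloxy)-6-ethenylphenoxy]phenyl}methanol
Conditions: Ph3PCH3Br (2.5 equiv), KOtBu (2.4 equiv), THF, 0 °C to rt
Reagents that add atoms: methyltriphenylphosphonium bromide, C[P+](c1ccccc1)(c1ccccc1)c1ccccc1.[Br-]
Why: Wittig methylenation of a non-enolizable aryl aldehyde; the excess ylide covers the free OH.

Step 4
Reactants: 5 {3-[2-(benzyloxy)-6-ethenylphenoxy]phenyl}methanol
Product: 7 2-{3-(benzyloxy)-2-[3-(hydroxymethyl)phenoxy]phenyl}ethan-1-ol, via alkylborane 6 (not isolated)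
Conditions: 9-BBN (2.5 equiv), THF, 0 °C to rt; then aq. NaOH, H2O2, 0 °C to rt
Reagents that add atoms: hydrogen peroxide, OO
Why: anti-Markovnikov hydroboration of the styrene with 9-BBN (the benzylic OH is carried as its borinate) and oxidation with retention should give the primary alcohol (hydroboration–oxidation).

Step 5
Reactants: 7 2-{3-(benzyloxy)-2-[3-(hydroxymethyl)phenoxy]phenyl}ethan-1-ol
Product: 8 1-(benzyloxy)-3-(2-chloroethyl)-2-[3-(chloromethyl)phenoxy]benzene
Conditions: PPh3, NCS, THF, 0 °C to rt
Reagents that add atoms: N-chlorosuccinimide, ClN1C(=O)CCC1=O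
Why: Appel-type deoxychlorination of both primary alcohols through alkoxyphosphonium ions under neutral conditions.

Step 6
Reactants: 9 methyl gallate
Product: 10 methyl 7-hydroxy-2,2-diphenyl-1,3-benzodioxole-5-carboxylate
Conditions: Ph2CCl2, neat, 170 °C
Reagents that add atoms: dichlorodiphenylmethane, ClC(Cl)(c1ccccc1)c1ccccc1
Why: ketalization of one vicinal pair of phenols; the symmetry of methyl gallate allows one product only, with a single free OH meta to the ester (the future ring A–O–ring B oxygen).

Step 7
Reactants: 10 methyl 7-hydroxy-2,2-diphenyl-1,3-benzodioxole-5-carboxylate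
Product: 11 7-hydroxy-N-methoxy-N-methyl-2,2-diphenyl-1,3-benzodioxole-5-carboxamide
Conditions: MeNHOMe·HCl, iPrMgCl, THF, −20 to 0 °C
Reagents that add atoms: N,O-dimethylhydroxylamine hydrochloride, CNOC.Cl
Why: aminolysis of the ester by the magnesium amide (Weinreb amide synthesis); the phenol is carried as its magnesium phenoxide and returns on work-up.

Step 8
Reactants: 8 1-(benzyloxy)-3-(2-chloroethyl)-2-[3-(chloromethyl)phenoxy]benzene; 11 7-hydroxy-N-methoxy-N-methyl-2,2-diphenyl-1,3-benzodioxole-5-carboxamide
Product: 13 2-{3-[2-(benzyloxy)-6-(2-chloroethyl)phenoxy]phenyl}-1-(7-hydroxy-2,2-diphenyl-1,3-benzodioxol-5-yl)ethan-1-one, via benzylic Grignard reagent 12 (not isolated)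
Conditions: 8, Mg, THF, 0 °C (slow addition); 11, iPrMgCl (1.0 equiv), THF, 0 °C; combine, 0 °C to rt; aq. NH4Cl
Reagents that add atoms: none
Why: magnesium should insert into the benzylic C–Cl bond far faster than into the primary alkyl chloride, and addition to the Weinreb amide stops at the chelated tetrahedral intermediate, giving the ketone on work-up (Weinreb ketone synthesis).

Step 9
Reactants: 13 the aryl benzyl ketone
Product: 14 (1S)-2-{3-[2-(benzyloxy)-6-(2-chloroethyl)phenoxy]phenyl}-1-(7-hydroxy-2,2-diphenyl-1,3-benzodioxol-5-yl)ethan-1-ol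
Conditions: RuCl[(S,S)-TsDPEN](p-cymene) (2 mol%), HCO2H–Et3N (5:2), EtOAc, 35 °C
Reagents that add atoms: none
Why: Noyori–Ikariya asymmetric transfer hydrogenation; the (S,S) catalyst delivers hydride to the face that gives the (S)-carbinol of aryl alkyl ketones (aryl–arene CH/π contact in the outer-sphere transition state), so the stereocentre is set by catalyst control.

Step 10
Reactants: 14 the (S)-phenol carbinol; 15 3-chlorocyclohex-2-en-1-one
Product: 16 3-aryloxycyclohex-2-en-1-one, the aryl being ring A of 14 bound through its free phenol oxygen (carbinol (S), OH free)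
Conditions: K2CO3, acetone, 50 °C
Reagents that add atoms: none
Why: addition–elimination of the phenoxide on the β-chloro enone gives the vinylogous aryl ester; this C(sp2)–O bond is the future diaryl ether, and carbonate should leave the secondary alcohol and the alkyl chloride untouched.

Step 11
Reactants: 16 the vinylogous ester carbinol
Product: 17 tert-butyldimethylsilyl ether of 16 (carbinol (S))
Conditions: TBSCl, imidazole, DMF, rt
Reagents that add atoms: tert-butyldimethylsilyl chloride, CC(C)(C)[Si](C)(C)Cl
Why: silylation of the only free OH removes the last acidic site before enolate chemistry and shields the electron-rich benzylic position in steps 13–15.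

Step 12
Reactants: 17 the chloride
Product: 18 the corresponding primary iodide (2-iodoethyl arm on ring C)
Conditions: NaI, 2-butanone, reflux
Reagents that add atoms: sodium iodide, [Na+].[I-]
Why: Finkelstein exchange at the primary alkyl chloride, driven by precipitation of NaCl, gives the electrophile for the ring closure.

Step 13
Reactants: 18 the iodo vinylogous ester
Product: 20 macrocyclic enone (18-membered ring; ring B as 6-alkyl-3-aryloxycyclohex-2-en-1-one, both C6 epimers; carbinol (S), OTBS), via lithium dienolate 19 (not isolated)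
Conditions: LDA (1.1 equiv), THF, −78 °C, 18 added slowly to 2 mM; then DMPU, −78 to 0 °C
Reagents that add atoms: none
Why: LDA removes at −78 °C the only kinetically accessible α-proton of the vinylogous ester, that on C6 (α′; C2 is vinylic and γ-deprotonation at C4 is the slower, thermodynamic pathway), to give the cross-conjugated lithium dienolate 19, whose C6 then displaces the primary iodide in an intramolecular SN2 reaction. The closest known reaction type is the Stork–Danheiser kinetic α′-alkylation of 3-alkoxycyclohex-2-enones with primary iodides, here run intramolecularly as a macrocyclizing enolate alkylation. One ring is closed, the 18-membered macrocycle, in an 18-exo-tet mode. The new stereocentre at C6 is not controlled (both epimers relative to the (S)-silyloxy carbon are expected) and need not be, since it becomes an sp2 carbon of ring B in step 15. The selectivities required are α′- over γ-enolization (kinetic base, low temperature), C- over O-alkylation (lithium enolate, soft iodide), substitution over E2 loss of HI from the 2-arylethyl iodide (weakly basic delocalized enolate, DMPU) and ring closure over oligomerization (high dilution, enolate fully formed before warming). The substrate secures chemoselectivity because it holds a single enolizable carbonyl and a single electrophile, all OH groups being capped (TBS, Bn, Ph2C ketal), and the three sp3 carbons of the cyclohexenone give the chain a bend that the flat para-linked ring B of the product lacks.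

Step 14
Reactants: 20 the macrocyclic enone
Product: 21 macrocyclic allylic alcohol (ring B as 6-alkyl-3-aryloxycyclohex-2-en-1-ol, mixture at C1 and C6; carbinol (S), OTBS), used crude
Conditions: DIBAL-H, CH2Cl2, −78 °C; Rochelle salt work-up
Reagents that add atoms: none
Why: 1,2-reduction of the vinylogous ester carbonyl as in the first half of a Stork–Danheiser sequence; the new carbinol centre is formed without control and is erased in step 15, and the neutral work-up avoids ionization of the product.

Step 15
Reactants: 21 the macrocyclic allylic alcohol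
Product: 23 macrocycle with aromatic ring B (carbinol (S) as TBS ether, ring C OBn, ring A Ph2C ketal), via dienyl ether 22 (not isolated)
Conditions: Burgess reagent, PhMe, 50 °C; then DDQ (1.05 equiv), 0 °C
Reagents that add atoms: none
Why: the Burgess sulfamate eliminates (syn-Ei, or E1 through the aryloxy-stabilized allyl cation) under anhydrous conditions to the 1-aryloxy-4-alkylcyclohexa-1,3-diene, so the ring A–O–ring B bond never meets water, and DDQ then dehydrogenates this dihydroarene (hydride abstraction, proton loss) with aromatization as driving force.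

Step 16
Reactants: 23 the silyl-protected macrocycle
Product: 24 the free (S)-carbinol (ring C OBn, ring A Ph2C ketal)
Conditions: TBAF, THF, 0 °C to rt
Reagents that add atoms: none
Why: fluoride-induced Si–O cleavage; all phenols are still capped, so the basic conditions should not endanger the product or the stereocentre.

Step 17
Reactants: 24 the protected macrocyclic carbinol
Product: 25 the target, (S)-configured
Conditions: H2 (1 atm), Pd(OH)2/C, EtOAc–MeOH, rt
Reagents that add atoms: none
Why: neutral hydrogenolysis of the benzyl ether and of the diphenylmethylene ketal should release the three phenols without acid or base, which the p-hydroxybenzylic alcohol would not tolerate; the stereocentre is not touched.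

**Compound list**

1 | 2-fluoro-3-hydroxybenzaldehyde | O=Cc1cccc(O)c1F | starting material
2 | 3-(benzyloxy)-2-fluorobenzaldehyde | O=Cc1cccc(OCc2ccccc2)c1F | intermediate
3 | 3-hydroxybenzyl alcohol | OCc1cccc(O)c1 | starting material
4 | 3-(benzyloxy)-2-[3-(hydroxymethyl)phenoxy]benzaldehyde | O=Cc1cccc(OCc2ccccc2)c1Oc1cccc(CO)c1 | intermediate
5 | {3-[2-(benzyloxy)-6-ethenylphenoxy]phenyl}methanol | C=Cc1cccc(OCc2ccccc2)c1Oc1cccc(CO)c1 | intermediate
6 | B-(2-arylethyl)-9-BBN from 5, benzylic oxygen as 9-BBN borinate | C1CCC2CCCC1B2CCc1cccc(OCc3ccccc3)c1Oc1cccc(COB3C4CCCC3CCC4)c1 | intermediate (not isolated)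
7 | 2-{3-(benzyloxy)-2-[3-(hydroxymethyl)phenoxy]phenyl}ethan-1-ol | OCCc1cccc(OCc2ccccc2)c1Oc1cccc(CO)c1 | intermediate
8 | 1-(benzyloxy)-3-(2-chloroethyl)-2-[3-(chloromethyl)phenoxy]benzene | ClCCc1cccc(OCc2ccccc2)c1Oc1cccc(CCl)c1 | intermediate
9 | methyl gallate | COC(=O)c1cc(O)c(O)c(O)c1 | starting material
10 | methyl 7-hydroxy-2,2-diphenyl-1,3-benzodioxole-5-carboxylate | COC(=O)c1cc(O)c2OC(c3ccccc3)(c3ccccc3)Oc2c1 | intermediate
11 | 7-hydroxy-N-methoxy-N-methyl-2,2-diphenyl-1,3-benzodioxole-5-carboxamide | CON(C)C(=O)c1cc(O)c2OC(c3ccccc3)(c3ccccc3)Oc2c1 | intermediate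
12 | {3-[2-(benzyloxy)-6-(2-chloroethyl)phenoxy]phenyl}methylmagnesium chloride | Cl[Mg]Cc1cccc(Oc2c(CCCl)cccc2OCc2ccccc2)c1 | intermediate (not isolated)
13 | 2-{3-[2-(benzyloxy)-6-(2-chloroethyl)phenoxy]phenyl}-1-(7-hydroxy-2,2-diphenyl-1,3-benzodioxol-5-yl)ethan-1-one | O=C(Cc1cccc(Oc2c(CCCl)cccc2OCc2ccccc2)c1)c1cc(O)c2OC(c3ccccc3)(c3ccccc3)Oc2c1 | intermediate
14 | (1S)-2-{3-[2-(benzyloxy)-6-(2-chloroethyl)phenoxy]phenyl}-1-(7-hydroxy-2,2-diphenyl-1,3-benzodioxol-5-yl)ethan-1-ol | ClCCc1cccc(OCc2ccccc2)c1Oc1cccc(C[C@H](O)c2cc(O)c3OC(c4ccccc4)(c4ccccc4)Oc3c2)c1 | intermediate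
15 | 3-chlorocyclohex-2-en-1-one | O=C1CCCC(Cl)=C1 | starting material
16 | vinylogous ester: 3-aryloxycyclohex-2-en-1-one on the ring A oxygen of 14, (S)-carbinol free | ClCCc1cccc(OCc2ccccc2)c1Oc1cccc(C[C@H](O)c2cc(OC3=CC(=O)CCC3)c3OC(c4ccccc4)(c4ccccc4)Oc3c2)c1 | intermediate
17 | TBS ether of 16, (S) | ClCCc1cccc(OCc2ccccc2)c1Oc1cccc(C[C@H](O[Si](C)(C)C(C)(C)C)c2cc(OC3=CC(=O)CCC3)c3OC(c4ccccc4)(c4ccccc4)Oc3c2)c1 | intermediate
18 | primary iodide corresponding to 17, (S) | ICCc1cccc(OCc2ccccc2)c1Oc1cccc(C[C@H](O[Si](C)(C)C(C)(C)C)c2cc(OC3=CC(=O)CCC3)c3OC(c4ccccc4)(c4ccccc4)Oc3c2)c1 | intermediate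
19 | lithium C1–O/C1=C6 dienolate of 18, (S) | ICCc1cccc(OCc2ccccc2)c1Oc1cccc(C[C@H](O[Si](C)(C)C(C)(C)C)c2cc(OC3=CC(O[Li])=CCC3)c3OC(c4ccccc4)(c4ccccc4)Oc3c2)c1 | intermediate (not isolated)
20 | macrocyclic enone: 18-membered ring, ring B as 6-alkyl-3-aryloxycyclohex-2-en-1-one (both C6 epimers), carbinol (S) as TBS ether | O=C1C=C2CCC1CCc1cccc(OCc3ccccc3)c1Oc1cccc(c1)C[C@H](O[Si](C)(C)C(C)(C)C)c1cc(O2)c2OC(c3ccccc3)(c3ccccc3)Oc2c1 | intermediate
21 | macrocyclic allylic alcohol: ring B as 6-alkyl-3-aryloxycyclohex-2-en-1-ol (mixture at C1 and C6), carbinol (S) as TBS ether | OC1C=C2CCC1CCc1cccc(OCc3ccccc3)c1Oc1cccc(c1)C[C@H](O[Si](C)(C)C(C)(C)C)c1cc(O2)c2OC(c3ccccc3)(c3ccccc3)Oc2c1 | intermediate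
22 | macrocyclic dienyl ether: ring B as 1-aryloxy-4-alkylcyclohexa-1,3-diene, carbinol (S) as TBS ether | C1C=C2CCC=1CCc1cccc(OCc3ccccc3)c1Oc1cccc(c1)C[C@H](O[Si](C)(C)C(C)(C)C)c1cc(O2)c2OC(c3ccccc3)(c3ccccc3)Oc2c1 | intermediate (not isolated)
23 | macrocycle with aromatic ring B; carbinol (S) as TBS ether, ring C OBn, ring A diphenylmethylene ketal | c1cc2ccc1CCc1cccc(OCc3ccccc3)c1Oc1cccc(c1)C[C@H](O[Si](C)(C)C(C)(C)C)c1cc(O2)c2OC(c3ccccc3)(c3ccccc3)Oc2c1 | intermediate
24 | macrocycle with free (S)-carbinol; ring C OBn, ring A diphenylmethylene ketal | c1cc2ccc1CCc1cccc(OCc3ccccc3)c1Oc1cccc(c1)C[C@H](O)c1cc(O2)c2OC(c3ccccc3)(c3ccccc3)Oc2c1 | intermediate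
25 | target, (S)-carbinol | Oc1cc2cc(c1O)Oc1ccc(cc1)CCc1cccc(O)c1Oc1cccc(c1)C[C@@H]2O | target

**Step count and risks**

Total step count: 17. Longest linear sequence: 15 steps (steps 1–5, then 8–17).

The three steps most likely to fail:

Step 13. The ring closure may be outrun by E2 loss of HI from the 2-arylethyl iodide, by intermolecular alkylation (oligomerization), or by proton transfer that scrambles the kinetic enolate. The fallback brings ring B in as an arene and makes the same bond by a B-alkyl Suzuki–Miyaura macrocyclization. It sets out from 14: Chan–Lam O-arylation with 4-bromophenylboronic acid (Cu(OAc)2, pyridine, 4 Å MS, CH2Cl2, air) should give the 4-bromophenyl ether F1, and TBSCl/imidazole its silyl ether F2. Dehydrochlorination of the 2-chloroethyl arm with KOtBu in THF would give the styrene F3. Hydroboration with 9-BBN forms the alkylborane F4 in the flask, and Pd(dppf)Cl2, AsPh3 and Cs2CO3 in DMF–THF–H2O under high dilution should close the ring. This comes back to the route at 23, so steps 10–15 are bypassed.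

Step 15. The allylic C–O bond may ionize and be captured by adventitious water, which would hydrolyze the vinylogous system and open the macrocycle at the ring A–O–ring B linkage. DDQ may also over-oxidize at the benzylic silyl ether. The fallback inverts the order: oxidize first, deoxygenate second. It sets out from 20: LDA/TMSCl would give the silyl dienol ether F5, and Pd(OAc)2 in MeCN (Saegusa–Ito oxidation followed by enolization) the phenol F6. PhNTf2/Cs2CO3 would give the aryl triflate F7, and Pd(OAc)2/dppf with HCO2H and Et3N in DMF at 60 °C (reductive detriflation) comes back to the route at 23.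

Step 17. Over-reduction may occur: once the para phenol is unveiled, the free benzylic C–OH bond on the electron-rich ring A may be hydrogenolysed. The fallback inverts the last two steps so that the carbinol is still silylated during hydrogenolysis. It sets out from 23: H2 over Pd(OH)2/C should give the silyl-protected triphenol F8, and Et3N·3HF in MeCN at rt then removes the silyl group under near-neutral conditions, coming back to the route at 25.

Further compounds
F1 | step 13 | 4-bromophenyl ether of the ring A phenol of 14, (S)-carbinol free | ClCCc1cccc(OCc2ccccc2)c1Oc1cccc(C[C@H](O)c2cc(Oc3ccc(Br)cc3)c3OC(c4ccccc4)(c4ccccc4)Oc3c2)c1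
F2 | step 13 | TBS ether of F1, (S) | ClCCc1cccc(OCc2ccccc2)c1Oc1cccc(C[C@H](O[Si](C)(C)C(C)(C)C)c2cc(Oc3ccc(Br)cc3)c3OC(c4ccccc4)(c4ccccc4)Oc3c2)c1
F3 | step 13 | styrene from F2 (vinyl on ring C), (S) | C=Cc1cccc(OCc2ccccc2)c1Oc1cccc(C[C@H](O[Si](C)(C)C(C)(C)C)c2cc(Oc3ccc(Br)cc3)c3OC(c4ccccc4)(c4ccccc4)Oc3c2)c1
F4 | step 13 | B-(2-arylethyl)-9-BBN from F3, (S), not isolated | C1CCC2CCCC1B2CCc1cccc(OCc3ccccc3)c1Oc1cccc(C[C@H](O[Si](C)(C)C(C)(C)C)c3cc(Oc4ccc(Br)cc4)c4OC(c5ccccc5)(c5ccccc5)Oc4c3)c1
F5 | step 15 | trimethylsilyl dienol ether of 20 (C1–OSiMe3, C1=C6), (S) | C[Si](C)(C)OC1C=C2CCC=1CCc1cccc(OCc3ccccc3)c1Oc1cccc(c1)C[C@H](O[Si](C)(C)C(C)(C)C)c1cc(O2)c2OC(c3ccccc3)(c3ccccc3)Oc2c1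
F6 | step 15 | macrocyclic phenol: ring B aromatic with OH ortho to the bridge CH2, (S) | Oc1cc2ccc1CCc1cccc(OCc3ccccc3)c1Oc1cccc(c1)C[C@H](O[Si](C)(C)C(C)(C)C)c1cc(O2)c2OC(c3ccccc3)(c3ccccc3)Oc2c1
F7 | step 15 | aryl triflate of F6, (S) | FC(F)(F)S(=O)(=O)Oc1cc2ccc1CCc1cccc(OCc3ccccc3)c1Oc1cccc(c1)C[C@H](O[Si](C)(C)C(C)(C)C)c1cc(O2)c2OC(c3ccccc3)(c3ccccc3)Oc2c1
F8 | step 17 | TBS ether of the target at the (S)-carbinol, all phenols free | c1cc2ccc1CCc1cccc(O)c1Oc1cccc(c1)C[C@H](O[Si](C)(C)C(C)(C)C)c1cc(O2)c(O)c(O)c1
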